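A ratio of 0.663 stands between the dawn run's fractional rate of starting-material loss and the winter run's, though dawn carries half the catalyst. A rate proportional to catalyst and inverse to second substrate gives 0.700 for these two charges, so the readings fit that order.

all flasks: starting material 0.48 M
- winter: second substrate 2.8 equiv; free catalyst 0.76 mol%; temperature 106 °C; run made earlier
- spring: second substrate 4.4 equiv; free catalyst 0.76 mol%; temperature 120 °C; run made earlier
- dawn: second substrate 2 equiv; free catalyst 0.38 mol%; temperature 106 °C; run made earlier
- Wednesday's: second substrate 2.00 equiv; free catalyst 0.76 mol%; temperature 125 °C; time 25 h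
- Thursday's: second substrate 2.00 equiv; free catalyst 0.76 mol%; temperature 100 °C; time 25 h

| run | time / h | over-reaction product / % | target / % | catalyst intermediate A / % | starting material / % |
|---|---|---|---|---|---|
| winter | 4.00 | 0.6 | 2.7 | 0 | 95.1 |
| winter | 8.00 | 0.3 | 6.8 | 0.8 | 93.3 |
| winter | 10.0 | 0.2 | 8.1 | 0.4 | 91.4 |
| winter | 15.0 | 1.0 | 11.6 | 0.2 | 88.2 |
| winter | 20.0 | 1.8 | 13.3 | 0 | 83.1 |
| winter | 25.0 | 3.4 | 16.5 | 0.2 | 79.8 |
| spring | 0.667 | 0.6 | 1.5 | 1.0 | 98.4 |
| spring | 1.00 | 0.5 | 2.0 | 0 | 99.2 |
| spring | 2.00 | 0.3 | 3.1 | 0 | 95.7 |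
| spring | 3.00 | 0.4 | 5.0 | 0 | 94.0 |
| spring | 4.00 | 0.5 | 6.4 | 0 | 92.7 |
| spring | 6.00 | 0.6 | 10.1 | 0.5 | 89.3 |
| spring | 10.0 | 3.7 | 15.0 | 0 | 82.4 |
| dawn | 2.00 | 0 | 1.3 | 0.3 | 98.9 |
| dawn | 6.00 | 0 | 2.7 | 0 | 97.0 |
| dawn | 12.0 | 0 | 5.0 | 0 | 94.0 |
| dawn | 20.0 | 0.3 | 10.2 | 0.5 | 89.5 |
| dawn | 25.0 | 0.3 | 11.3 | 0 | 86.1 |

(standard deviation of a reading: 0.5 percentage points)



* which of these there is most of at the end, counted by the starting material in it, Wednesday's (starting material / over-reaction product / catalyst intermediate A / target)
* which of these there is most of at the end, counted by the starting material in it, Thursday's (starting material / over-reaction product / catalyst intermediate A / target)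
* amount of the one of these that there is most of at the end, in percent of the starting material charged, Wednesday's
* amount of the one of these that there is most of at the end, in percent of the starting material charged, Thursday's

The quantity to carry is the recipe rate: the fractional loss of starting material per hour, ln(charged/left)/time, rescaled by that order to 0.76 mol% of free catalyst and 2.00 equiv of second substrate, here taken from the winter run, with dawn beside it as a comparison. The two runs at 106 °C and the hotter spring run give:

winter: 0.0126 h⁻¹
dawn: 0.0120 h⁻¹

spring, at 120 °C: 0.0426 h⁻¹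

Taking the logarithm of the rate as straight in temperature from winter to spring, which stretches that step beyond its span on Wednesday's, the two flasks start at:

Wednesday's, 125 °C: 0.0657 h⁻¹
Thursday's, 100 °C: 0.00751 h⁻¹

This reckoning lets the rate slow with the starting material as it runs down and holds the second substrate at its charge; the readings do not include the second substrate. Over 25 h the rate, and with it the starting material, falls to:

Wednesday's: 19.3 %
Thursday's: 82.9 %

By this reckoning Thursday's stays mostly starting material, more than the 17.1 % reckoned as reacted. By the same reckoning Wednesday's has 80.7 % reacted, and half of that, 40.3 %, is more than the starting material reckoned as left. Spring's last reading puts the target's half-life in that run near 14.1 h, shorter than Wednesday's 25 h, so this reckoning expects over-reaction product to lead on Wednesday's.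

The forecast differs on Wednesday's, giving starting material at 58 % there and starting material at 86 % on Thursday's: “The starting material stays the largest pool in both runs”.

Wednesday's ends with over-reaction product at 65.4 % and starting material at 18.6 %, against 19.3 % reckoned; Thursday's ends with starting material at 84.1 %, against 82.9 %.

    catalyst intermediate A → free catalyst + target (k = 0.00154 s⁻¹, Ea = 100 kJ mol⁻¹)
    free catalyst + target → free catalyst + over-reaction product (k = 0.00478 L mol⁻¹ s⁻¹, Ea = 59.0 kJ mol⁻¹)
    catalyst intermediate B → free catalyst + second product (k = 8.94 × 10⁻⁴ s⁻¹, Ea = 119 kJ mol⁻¹)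
    second substrate + free catalyst ⇌ catalyst intermediate B (K = 12.9 L mol⁻¹, k = 0.00450 L mol⁻¹ s⁻¹, Ea = 60.0 kJ mol⁻¹, ΔH = −5.00 kJ mol⁻¹)
    starting material + free catalyst ⇌ catalyst intermediate A (K = 2.60 L mol⁻¹, k = 0.00679 L mol⁻¹ s⁻¹, Ea = 84.0 kJ mol⁻¹, ΔH = −52.0 kJ mol⁻¹)
    (constants at 100 °C)

At 25.0 h in Thursday's flask, catalyst intermediate B is the resting state, holding 62.7 % of the catalyst, with free catalyst at 22.5 %. The recipe rate 0.0126 h⁻¹, carried to 100 °C as 0.00751 h⁻¹ and scaled to 1.9 mol% of free catalyst in an otherwise unchanged Thursday's flask, leaves 62.5 % of the starting material at 25 h; that flask holds 60.7 %.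

The runs are calculated with constants of no real substance.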